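Readings and results were computed with constants of no real substance.

- time, not beyond 50 min, at which the flask holds most target
- the amount of target, in percent of the starting material charged, at that time
- the first time at which target reaches 36%, in the same percent, in min

all flasks: starting material 0.14 M; free catalyst 14 mM

| charge | protic impurity | remark | time |
|---|---|---|---|
| elm | 0.070 M | the very flask that is asked about, followed so far |  |
| flask | 0.0700 M |  | 50 min |

- elm (time / min: target / %, starting material / %): 0.500: 29.3, 45.5; 1.00: 54.9, 13.2; 2.50: 71.0, 1.1; 5.00: 68.3, 0.2; 12.0: 62.0, 0; 25.0: 64.6, 0

(readings scatter by 1 percentage point)



Starting material cannot be what eats the target late in this flask: it reads 1.1% at 2.50 min and 0% at 12.0 min, yet target falls from 71.0% to 62.0%. The protic impurity was charged at 50.0% of the starting material, but the fall stops after a few points, much closer to the catalyst charge, which is 10.0% of the starting material. So I suppose that free catalyst dies on target, one for one, and is the limiting reagent of this loss.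

Dividing the rate of target loss by the rate of catalyst loss removes time, which leaves a count. The two late readings average 63.3%, so the slip from the peak reading is 7.7 percentage points. Dividing this by the catalyst share gives 0.770, the target lost per catalyst charged, which stays below one. The highest amount I can allow is then the plateau plus the catalyst share, 73.3%, so I commit to a best between that and the peak reading.

The weak link is the plateau: its two readings differ by 2.6 points. The 12.0 min reading alone gives 0.900 and the 25.0 min reading alone gives 0.640, and both stay below one.

The forecast gives 2.7 min (1.9 min to 3.8 min), 71.5% (69.8% to 73.5%) and 0.63 min (0.56 min to 0.7 min), and says of the tail “this looks like a plateau near 63%, from catalyst death or equilibrium”.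

The flask peaks at 1.87 min with 71.2% and reaches 36% at 0.617 min; the forecast's peak time is late, while its amount and first time hold.

    starting material + protic impurity → quenched substrate (k = 0.0950 L mol⁻¹ s⁻¹)
    starting material + free catalyst → catalyst intermediate (k = 11.0 L mol⁻¹ s⁻¹)
    starting material + target → side product (k = 0.0500 L mol⁻¹ s⁻¹)
    catalyst intermediate → free catalyst + target (k = 0.120 s⁻¹)
    free catalyst + target → spent catalyst (k = 0.0440 L mol⁻¹ s⁻¹)

At 0.483 min this flask makes target 10.6 times faster than it uses it up, and at the peak its starting material stands at 0.0518%. From there it slips to 63.1% by 50.0 min, which is 0.807 target lost per catalyst charged. For the neighbour charged with 0.024 M of free catalyst, my 0.770 gives a slip of 13 points, and that neighbour falls from 80.1% to 65.8%.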